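## Analysis of the target

Target 22 is an unbranched C17 chain acylated at O3 by linoleic acid. It carries a vinyl group (C1=C2), the carbinol ester carbon C3, a conjugated diyne (C4≡C5–C6≡C7), one methylene (C8), an oxirane across C9–C10 and a heptyl tail (C11–C17); the oxirane is the only ring. Read from the SMILES, the three stereocentres are C3 (S), C9 (R) and C10 (R), and the two oxirane substituents are trans. C9 and C10 are neighbours, but C3 is separated from C9 by four sp carbons and a methylene, so nothing can relay configuration between the two ends, and a C3 epimer would be practically inseparable from 22. The sensitive sites are the allylic and propargylic C3–O bond, the light-sensitive diyne, the C8 hydrogens between alkyne and oxirane (base can trigger eliminative ring opening), the oxirane itself, and the skipped (9Z,12Z)-diene of the acyl chain, which rules out hydrogenation and radical or oxidising conditions once it is present. The difficulty is that the oxirane is a trans-dialkyl epoxide with a methylene on each side and no directing group in the final skeleton, yet both of its centres must be set absolutely and independently of C3. The strategy rests on the run C7–C8–C9–C10–C11, which maps atom for atom onto C1–C5 of 2-deoxy-D-ribose 1: the aldehyde carbon becomes C7, the methylene C8, the two carbinol carbons C9 and C10, and the hydroxymethyl carbon C11. The sugar has the configuration of C10 as it stands and the opposite configuration at C9, which is what an oxirane closure by backside displacement at C9 with retention of O10 requires.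

## Retrosynthetic reasoning

**C3–O acyl bond.** Target 22 is cut into diynol 20 and linoleic acid 21. The ester comes last because the skipped diene of 21 and the ester itself should not meet amines, copper salts or organometallic reagents. The forward step has to acylate a secondary, doubly activated alcohol under neutral conditions without ionising C3 or touching the oxirane.

**C5–C6 bond of the diyne.** Diynol 20 is cut between the two alkynes into terminal alkyne 13 and bromoalkyne 19. This cut puts the C3 stereocentre in one fragment and the C9/C10 pair in the other, so each can be made and checked for enantiomeric purity separately before union; no other cut separates the two stereochemical problems as cleanly. The forward reaction is a copper-catalysed sp–sp heterocoupling that must be mild enough for the oxirane and the C8 hydrogens.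

**The C1–C5 fragment.** Bromoalkyne 19 comes from silylalkyne 18 by exchange of silicon for bromine. Alcohol 18 comes from racemate 17 by enzymatic kinetic resolution, and 17 from silylacetylene 14 and acrolein 15 by forming the C3–C4 bond. The silyl group first makes the two unsaturated substituents at C3 very different in size for the enzyme and then serves as the handle for bromination.

**C11–C12 bond.** The sugar ends at C11, so the six remaining carbons of 13 are attached by an sp3–sp3 coupling of triflate 10 with hexylmagnesium bromide 12, made from 1-bromohexane 11. The bond is cut here because C11 is a primary, non-stereogenic carbon. The forward displacement has to be faster than opening of the neighbouring oxirane. Triflate 10 comes from epoxy alcohol 9.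

**C9–O bond of the oxirane.** Epoxy alcohol 9 is opened to diol mesylate 8, which comes from ketal 7. The oxirane oxygen is O10 of the sugar; C9 carries the leaving group and is inverted on closure, which turns the erythro arrangement of the sugar into the trans ring. This requires O9 to be singled out among three hydroxyls. That is done in alcohol 6, where O10 and O11 are tied up as the terminal ketal, and 6 comes from its ketal isomer 5 by migration.

**C6–C7 bond.** Alkyne 5 is cut to lactol 2 and diazophosphonate 3, which acts through its deacylated form 4. A one-carbon homologation turns the masked aldehyde carbon of the sugar directly into C7 at the alkyne oxidation level and frees O11 as the handle for the chain extension. Compound 5 then holds C6–C11 with both oxygens and the correct configuration at C10.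

**The ketal.** Lactol 2 comes from 2-deoxy-D-ribose 1 by ketalisation of its cis-3,4-diol.

## Alternatives that were turned down

Alternative 1: The two C–O bonds of the oxirane are cut last, back to the (E)-C9=C10 alkene of a silyl-protected enediyne A1, the tert-butyldimethylsilyl ether of (3S,9E)-heptadeca-1,9-dien-4,6-diyn-3-ol. In the forward direction a chiral dioxirane, generated in the flask from a carbohydrate-derived ketone catalyst and a peroxy salt, would transfer oxygen to that alkene and give A2, the silyl ether of the (3S,9R,10R)-epoxy diynol. In its favour, the fragile oxirane appears at the latest possible stage, the step is catalytic, and trans-disubstituted alkenes are the best substrate class for this oxidant. The terminal vinyl group is monosubstituted and deactivated by the C3 oxygen, so site selectivity is plausible. Against it, the alkene is flanked by two unbranched methylene chains, so facial discrimination relies only on the catalyst and is unlikely to be complete; the minor (9S,10S) oxirane would be a diastereomer of A2 with its stereocentres six atoms apart and could not be removed. The C8 methylene of A1 is both allylic and propargylic, and the buffered basic aqueous medium of the oxidation invites isomerisation into conjugation; the diyne is itself oxidisable. This alternative is shorter and more convergent than the chosen route. In its place the chosen route takes C10 unchanged from the sugar and sets C9 by a stereospecific displacement, so the configuration of the oxirane does not depend on catalyst selectivity.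

Alternative 2: The C8–C9 bond is cut, with the oxirane traced back to a chlorohydrin. In the forward direction (2S)-2-chlorononanal A3 and allenylboronic acid pinacol ester A4 would react under a chiral phosphoric acid to give (4R,5S)-5-chlorododec-1-yn-4-ol A5, with the new carbinol anti to the chloride; base would then close A5 directly to 13 with inversion at the chlorine-bearing carbon. In its favour, one C–C bond formation delivers the alkyne, C8, both hetero-substituted carbons and the complete heptyl chain. The anti relationship is also the intrinsic preference of nucleophilic additions to α-chloro aldehydes, so catalyst and substrate control can reinforce each other. Alkyne 13 would be reached in about three steps where the chosen route needs seven, and no organometallic displacement next to a terminal alkyne is needed; on step economy this alternative is clearly stronger. Against it, A3 is configurationally labile: its α-hydrogen is acidic, and the acid catalyst that activates A4 can also promote enolisation, so the C10 configuration rests on a centre that can erode during the step that sets C9. Two catalyst-controlled events in sequence each leave a minor isomer, all intermediates are oils that cannot be upgraded by crystallisation, and every stereoisomer of 13 ends as an inseparable diastereomer of 22. In place of brevity the chosen route offers configurationally stable intermediates (ketals, a mesylate) and the absolute configuration of a sugar.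

Alternative 3: The C3–C4 bond is cut between the carbinol carbon and the diyne. In the forward direction the terminal diyne (2R,3R)-2-heptyl-3-(penta-2,4-diyn-1-yl)oxirane A6 would add, as its alkynylzinc species, to acrolein A7 (the same compound as 15) under a chiral dinuclear zinc catalyst, giving the (3S,9R,10R)-epoxy diynol A8, which is identical with 20. In its favour, C3 is set catalytically without discarding half of a racemate, the enal is the cheapest possible, and the union is the last skeletal step; for material economy at C3 it is stronger than a resolution. Against it, this disconnection solves only C3: A6 still needs the whole oxirane problem solved first and would have to be made from 13 by a further two-carbon extension, so the linear sequence grows. A6 is a terminal skipped diyne next to an oxirane and is expected to be much less stable than 13. Acrolein offers the catalyst only the difference between hydrogen and vinyl and polymerises readily, so incomplete selectivity at C3 is likely, and the C3 epimer cannot be separated from A8. Lewis-acidic zinc alkoxides are also a hazard for the oxirane. The chosen route sets C3 in a five-carbon fragment whose enantiomeric purity can be measured and raised before coupling, and the coupling itself has no stereochemical consequence.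

Key step: step 2

Remark on the chemistry: lactol 2 is made and used as its anomeric mixture, since both anomers open to the same hydroxy aldehyde. The lipase in step 9 is assumed to follow the usual size-based preference for secondary alcohols (silylethynyl as the large group, vinyl as the medium one); the configuration and enantiomeric purity of 18 are to be confirmed by Mosher ester analysis before it is carried on.

## Route

Step 1
Reactants: 1 2-deoxy-D-ribose
Product: 2 2-deoxy-3,4-O-isopropylidene-D-erythro-pentopyranose (anomeric mixture)
Conditions: 2-methoxypropene, PPTS (cat.), EtOAc, 0 °C → rt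
Reagents that add atoms: 2-methoxypropene, COC(C)=C
Why: Acid-catalysed ketal transfer from the enol ether; in the pyranose form only the cis-3,4-diol can span a five-membered ketal, so the anomeric hydroxyl stays free and no stereocentre is touched.

Step 2
Reactants: 2 2-deoxy-3,4-O-isopropylidene-D-erythro-pentopyranose; 3 dimethyl (1-diazo-2-oxopropyl)phosphonate
Product: 5 [(4R,5S)-2,2-dimethyl-5-(prop-2-yn-1-yl)-1,3-dioxolan-4-yl]methanol, via dimethyl (diazomethyl)phosphonate 4 (not isolated)
Conditions: K2CO3, MeOH, 0 °C → 40 °C
Reagents that add atoms: none
Why: Carbonate in methanol cleaves the acetyl group of 3 as methyl acetate and gives the anion of 4, while lactol 2 is in ring–chain equilibrium with a small amount of its hydroxy aldehyde, so the pyranose opens as the aldehyde is consumed. The phosphonate anion adds to the aldehyde carbon (the future C7), the oxaphosphetane collapses in a Horner–Wadsworth–Emmons-type cycloelimination of dimethyl phosphate to a diazoalkene, this loses dinitrogen to an alkylidene carbene, and a 1,2-hydrogen shift gives the terminal alkyne with the new carbon as C6. The closest known reaction type is the Seyferth–Gilbert homologation in its Ohira–Bestmann form applied to protected sugar lactols. No ring is closed and no stereocentre is created; the step needs preservation of the two existing centres and chemoselectivity. C8 is a methylene, so there is no α-stereocentre to epimerise, and the β-oxygen O9 is held in the cis-fused dioxolane as a poor leaving group, so E1cB elimination from the transient aldehyde should be slower than its capture by the phosphonate anion under these weakly basic conditions. The 1,2-hydrogen shift of an aldehyde-derived alkylidene carbene is faster than insertion into the C10–H or O11–H bonds, which secures the alkyne over cyclised by-products. An excess of 3 and gentle warming compensate for the low stationary concentration of the open-chain aldehyde.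

Step 3
Reactants: 5 [(4R,5S)-2,2-dimethyl-5-(prop-2-yn-1-yl)-1,3-dioxolan-4-yl]methanol
Product: 6 (1S)-1-[(4R)-2,2-dimethyl-1,3-dioxolan-4-yl]but-3-yn-1-ol
Conditions: CSA (cat.), acetone, rt; then Et3N
Reagents that add atoms: none
Why: Acid-catalysed ketal migration under thermodynamic control; the cis-4,5-disubstituted dioxolane of 5 is strained relative to the monosubstituted terminal dioxolane of 6, and the six-membered O9/O11 ketal is disfavoured by an axial methyl group, so the equilibrium should lie on the side of 6 (recovered 5 is recycled). Only bonds to the ketal carbon are exchanged, so C9 and C10 keep their configuration.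

Step 4
Reactants: 6 (1S)-1-[(4R)-2,2-dimethyl-1,3-dioxolan-4-yl]but-3-yn-1-ol
Product: 7 (1S)-1-[(4R)-2,2-dimethyl-1,3-dioxolan-4-yl]but-3-yn-1-yl methanesulfonate
Conditions: MsCl, Et3N, CH2Cl2, 0 °C
Reagents that add atoms: methanesulfonyl chloride, CS(=O)(=O)Cl
Why: O-sulfonylation of the only free hydroxyl; the C9–O bond is not broken, so C9 remains S and now carries the leaving group.

Step 5
Reactants: 7 (1S)-1-[(4R)-2,2-dimethyl-1,3-dioxolan-4-yl]but-3-yn-1-yl methanesulfonate
Product: 9 [(2R,3R)-3-(prop-2-yn-1-yl)oxiran-2-yl]methanol, via (2R,3S)-1,2-dihydroxyhex-5-yn-3-yl methanesulfonate 8 (not isolated)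
Conditions: TsOH·H2O (cat.), MeOH/H2O, rt; then K2CO3, 0 °C → rt
Reagents that add atoms: none
Why: Acid hydrolysis of the terminal ketal leaves the mesylate intact; carbonate then generates the C10 alkoxide, which displaces the C9 mesylate in an intramolecular Williamson reaction (3-exo-tet) with inversion at C9 (S to R), while C10 keeps its oxygen and stays R, giving the trans-2,3-epoxy alcohol. O11 could only close a four-membered ring, which is much slower; low temperature and a short reaction time limit Payne rearrangement and methanolysis.

Step 6
Reactants: 9 [(2R,3R)-3-(prop-2-yn-1-yl)oxiran-2-yl]methanol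
Product: 10 [(2R,3R)-3-(prop-2-yn-1-yl)oxiran-2-yl]methyl trifluoromethanesulfonate
Conditions: Tf2O, 2,6-lutidine, CH2Cl2, −78 °C; cold work-up, used at once
Reagents that add atoms: trifluoromethanesulfonic anhydride, O=S(=O)(OS(=O)(=O)C(F)(F)F)C(F)(F)F
Why: Sulfonylation of the primary alcohol at low temperature with a hindered base; oxirane and alkyne do not react and no stereocentre is involved.

Step 7
Reactants: 10 [(2R,3R)-3-(prop-2-yn-1-yl)oxiran-2-yl]methyl trifluoromethanesulfonate; 11 1-bromohexane
Product: 13 (2R,3R)-2-heptyl-3-(prop-2-yn-1-yl)oxirane, via hexylmagnesium bromide 12 (not isolated)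
Conditions: Mg, Et2O, rt (11 → 12, about 3 equiv); then 10, CuI (10 mol %), Et2O, −78 → −30 °C; NH4Cl (aq.)
Reagents that add atoms: none
Why: Copper-catalysed Grignard cross-coupling at a primary triflate; displacement of triflate by the alkylcuprate formed in the flask should be far faster than attack on the disubstituted oxirane at these temperatures. The excess of 12 covers any deprotonation of the terminal alkyne, whose magnesium acetylide does not alkylate and is reprotonated on work-up; C11 is a methylene, so C9 and C10 are untouched.

Step 8
Reactants: 14 ethynyl(trimethyl)silane; 15 acrolein
Product: 17 rac-5-(trimethylsilyl)pent-1-en-4-yn-3-ol, via lithium (trimethylsilyl)acetylide 16 (not isolated)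
Conditions: n-BuLi, THF, −78 °C; then 15, −78 °C; NH4Cl (aq.)
Reagents that add atoms: none
Why: 1,2-Addition of a lithium acetylide to an enal at low temperature forms the C3–C4 bond; the product is racemic at this stage.

Step 9
Reactants: 17 rac-5-(trimethylsilyl)pent-1-en-4-yn-3-ol
Product: 18 (3S)-5-(trimethylsilyl)pent-1-en-4-yn-3-ol (recovered unreacted alcohol)
Conditions: lipase from Pseudomonas fluorescens, vinyl acetate, hexane, rt, run to just beyond half conversion
Reagents that add atoms: none
Why: Enzymatic kinetic resolution by irreversible transesterification; with silylethynyl as the large and vinyl as the medium substituent the lipase is expected to acetylate the (R)-alcohol and leave the (S)-alcohol, and running past half conversion should leave 18 in high enantiomeric purity. This sets C3.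

Step 10
Reactants: 18 (3S)-5-(trimethylsilyl)pent-1-en-4-yn-3-ol
Product: 19 (3S)-5-bromopent-1-en-4-yn-3-ol
Conditions: NBS, AgNO3 (cat.), acetone, rt, dark
Reagents that add atoms: N-bromosuccinimide, O=C1CCC(=O)N1Br
Why: Silver-catalysed desilylative bromination; the silver acetylide formed from the alkynylsilane is brominated by NBS, and the carbinol centre is not involved.

Step 11
Reactants: 13 (2R,3R)-2-heptyl-3-(prop-2-yn-1-yl)oxirane; 19 (3S)-5-bromopent-1-en-4-yn-3-ol
Product: 20 (3S,9R,10R)-9,10-epoxyheptadec-1-ene-4,6-diyn-3-ol
Conditions: CuCl (cat.), NH2OH·HCl, EtNH2 (aq.), MeOH, 0 °C, slow addition of 19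
Reagents that add atoms: none
Why: Cadiot–Chodkiewicz coupling; the copper acetylide of 13 couples with bromoalkyne 19 to form the C5–C6 bond, and hydroxylamine keeps copper in its monovalent state so that oxidative homocoupling is suppressed. Low temperature and a short reaction time should spare the oxirane and the C8 hydrogens; no stereocentre takes part.

Step 12
Reactants: 20 (3S,9R,10R)-9,10-epoxyheptadec-1-ene-4,6-diyn-3-ol; 21 linoleic acid
Product: 22 (3S,9R,10R)-9,10-epoxyheptadec-1-ene-4,6-diyn-3-yl (9Z,12Z)-octadeca-9,12-dienoate
Conditions: EDC·HCl, DMAP (cat.), CH2Cl2, 0 °C → rt, argon, dark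
Reagents that add atoms: none
Why: Steglich esterification; the carbodiimide activates 21 and DMAP transfers the acyl group to O3, so the C3–O bond is never broken and C3 stays S. The near-neutral conditions should leave oxirane, diyne and the skipped Z,Z-diene intact.

## Compound list

1 | 2-deoxy-D-ribose | O=CC[C@H](O)[C@H](O)CO | starting material
2 | 2-deoxy-3,4-O-isopropylidene-D-erythro-pentopyranose (anomeric mixture) | OC1C[C@@H]2OC(C)(C)O[C@@H]2CO1 | intermediate
3 | dimethyl (1-diazo-2-oxopropyl)phosphonate | CC(=O)C(=[N+]=[N-])P(=O)(OC)OC | starting material
4 | dimethyl (diazomethyl)phosphonate (formed in the flask, not isolated) | COP(=O)(OC)C=[N+]=[N-] | intermediate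
5 | [(4R,5S)-2,2-dimethyl-5-(prop-2-yn-1-yl)-1,3-dioxolan-4-yl]methanol | C#CC[C@@H]1OC(C)(C)O[C@@H]1CO | intermediate
6 | (1S)-1-[(4R)-2,2-dimethyl-1,3-dioxolan-4-yl]but-3-yn-1-ol | C#CC[C@H](O)[C@H]1COC(C)(C)O1 | intermediate
7 | (1S)-1-[(4R)-2,2-dimethyl-1,3-dioxolan-4-yl]but-3-yn-1-yl methanesulfonate | C#CC[C@H](OS(C)(=O)=O)[C@H]1COC(C)(C)O1 | intermediate
8 | (2R,3S)-1,2-dihydroxyhex-5-yn-3-yl methanesulfonate (not isolated) | C#CC[C@H](OS(C)(=O)=O)[C@H](O)CO | intermediate
9 | [(2R,3R)-3-(prop-2-yn-1-yl)oxiran-2-yl]methanol | C#CC[C@H]1O[C@@H]1CO | intermediate
10 | [(2R,3R)-3-(prop-2-yn-1-yl)oxiran-2-yl]methyl trifluoromethanesulfonate | C#CC[C@H]1O[C@@H]1COS(=O)(=O)C(F)(F)F | intermediate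
11 | 1-bromohexane | CCCCCCBr | starting material
12 | hexylmagnesium bromide (not isolated) | CCCCCC[Mg]Br | intermediate
13 | (2R,3R)-2-heptyl-3-(prop-2-yn-1-yl)oxirane | C#CC[C@H]1O[C@@H]1CCCCCCC | intermediate
14 | ethynyl(trimethyl)silane | C#C[Si](C)(C)C | starting material
15 | acrolein | C=CC=O | starting material
16 | lithium (trimethylsilyl)acetylide (not isolated) | [Li]C#C[Si](C)(C)C | intermediate
17 | rac-5-(trimethylsilyl)pent-1-en-4-yn-3-ol | C=CC(O)C#C[Si](C)(C)C | intermediate
18 | (3S)-5-(trimethylsilyl)pent-1-en-4-yn-3-ol | C=C[C@@H](C#C[Si](C)(C)C)O | intermediate
19 | (3S)-5-bromopent-1-en-4-yn-3-ol | C=C[C@@H](C#CBr)O | intermediate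
20 | (3S,9R,10R)-9,10-epoxyheptadec-1-ene-4,6-diyn-3-ol | C=C[C@@H](C#CC#CC[C@H]1O[C@@H]1CCCCCCC)O | intermediate
21 | linoleic acid, (9Z,12Z)-octadeca-9,12-dienoic acid | CCCCC/C=C\C/C=C\CCCCCCCC(=O)O | starting material
22 | (3S,9R,10R)-9,10-epoxyheptadec-1-ene-4,6-diyn-3-yl (9Z,12Z)-octadeca-9,12-dienoate | C=C[C@@H](C#CC#CC[C@H]1O[C@@H]1CCCCCCC)OC(=O)CCCCCCC/C=C\C/C=C\CCCCC | target

## Step count and least certain steps

Total step count: 12. Longest linear sequence: 9 steps (steps 1–7, 11 and 12, from 1); the side branch (steps 8–10) joins at step 11.

**Step 2 (key step).** The open-chain aldehyde is present only in low concentration, so alkynylation may be slow enough for β-elimination of the ketal oxygen or decay of the diazophosphonate anion to compete. The fallback sets out from 2 and comes back at 5. A Wittig reaction of 2 with the ylide from (chloromethyl)triphenylphosphonium chloride and NaHMDS in THF should give the chloroalkene [(4R,5S)-5-(3-chloroprop-2-en-1-yl)-2,2-dimethyl-1,3-dioxolan-4-yl]methanol F1 as an E/Z mixture. Treatment of F1 with n-BuLi (3 equiv, THF, −78 → 0 °C) should then eliminate hydrogen chloride and give 5 after protonation.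

**Step 3.** The ketal equilibrium may not lie far enough on the side of the terminal dioxolane, or the six-membered ketal may form, which would make the separation from 5 wasteful. The fallback sets out from 5 and comes back at 6. Hydrolysis in aqueous acetic acid should give (2R,3S)-hex-5-yne-1,2,3-triol F2. Kinetically controlled ketalisation of F2 with one equivalent of 2-methoxypropene and PPTS in DMF at 0 °C should then engage the primary hydroxyl first and close onto the neighbouring O10 to give 6.

**Step 7.** Deprotonation of the terminal alkyne may tie up the copper catalyst, and magnesium halide or the Grignard reagent may open the oxirane before the triflate is displaced. The fallback sets out from 9 and comes back at 13. Double deprotonation of 9 with n-BuLi (2.1 equiv, THF, −78 °C) and quenching with Me3SiCl should give trimethyl{[(2R,3R)-3-(3-(trimethylsilyl)prop-2-yn-1-yl)oxiran-2-yl]methoxy}silane F3, which is not isolated. Brief treatment with citric acid in methanol cleaves only the silyl ether and gives {(2R,3R)-3-[3-(trimethylsilyl)prop-2-yn-1-yl]oxiran-2-yl}methanol F4. Triflation as in step 6 gives {(2R,3R)-3-[3-(trimethylsilyl)prop-2-yn-1-yl]oxiran-2-yl}methyl trifluoromethanesulfonate F5. Coupling with 12 and catalytic CuI as in step 7, now without an acidic C–H, gives (2R,3R)-2-heptyl-3-[3-(trimethylsilyl)prop-2-yn-1-yl]oxirane F6, and K2CO3 in MeOH at 0 °C removes the silyl group to give 13.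

**Step 9.** The enzyme may discriminate poorly between the two unsaturated substituents, or prefer the other enantiomer, which would leave 18 in insufficient purity. The fallback sets out from 17 and comes back at 18. A Sharpless kinetic resolution with Ti(OiPr)4, L-(+)-diisopropyl tartrate and t-BuOOH over 4 Å molecular sieves in CH2Cl2 at −20 °C is expected to epoxidise the (R)-enantiomer selectively to the erythro epoxy alcohol (1S)-1-[(2R)-oxiran-2-yl]-3-(trimethylsilyl)prop-2-yn-1-ol F7 and to leave 18 unreacted. If the lipase merely shows the opposite preference, methanolysis of the acetate formed in step 9 gives 18 without any change of route.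

**Step 11.** Reductive homocoupling of 19 may consume it, and the amine may open the oxirane or isomerise the skipped system at C8. The fallback sets out from 13 and 18 and comes back at 20, with the roles of the partners reversed. Treatment of 13 with NBS and catalytic AgNO3 in acetone gives (2R,3R)-2-(3-bromoprop-2-yn-1-yl)-3-heptyloxirane F8. Treatment of 18 with K2CO3 in MeOH gives (3S)-pent-1-en-4-yn-3-ol F9. F8 is then added slowly to an excess of F9 with CuCl, NH2OH·HCl and aqueous EtNH2 in MeOH at 0 °C, so that the valuable fragment is the electrophile and is consumed by an excess of the cheap acetylide.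

## Further compounds

F1 | step 2 | [(4R,5S)-5-(3-chloroprop-2-en-1-yl)-2,2-dimethyl-1,3-dioxolan-4-yl]methanol (E/Z mixture) | ClC=CC[C@@H]1OC(C)(C)O[C@@H]1CO
F2 | step 3 | (2R,3S)-hex-5-yne-1,2,3-triol | C#CC[C@H](O)[C@H](O)CO
F3 | step 7 | trimethyl{[(2R,3R)-3-(3-(trimethylsilyl)prop-2-yn-1-yl)oxiran-2-yl]methoxy}silane | C[Si](C)(C)C#CC[C@H]1O[C@@H]1CO[Si](C)(C)C
F4 | step 7 | {(2R,3R)-3-[3-(trimethylsilyl)prop-2-yn-1-yl]oxiran-2-yl}methanol | C[Si](C)(C)C#CC[C@H]1O[C@@H]1CO
F5 | step 7 | {(2R,3R)-3-[3-(trimethylsilyl)prop-2-yn-1-yl]oxiran-2-yl}methyl trifluoromethanesulfonate | C[Si](C)(C)C#CC[C@H]1O[C@@H]1COS(=O)(=O)C(F)(F)F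
F6 | step 7 | (2R,3R)-2-heptyl-3-[3-(trimethylsilyl)prop-2-yn-1-yl]oxirane | C[Si](C)(C)C#CC[C@H]1O[C@@H]1CCCCCCC
F7 | step 9 | (1S)-1-[(2R)-oxiran-2-yl]-3-(trimethylsilyl)prop-2-yn-1-ol | C[Si](C)(C)C#C[C@H](O)[C@H]1CO1
F8 | step 11 | (2R,3R)-2-(3-bromoprop-2-yn-1-yl)-3-heptyloxirane | BrC#CC[C@H]1O[C@@H]1CCCCCCC
F9 | step 11 | (3S)-pent-1-en-4-yn-3-ol | C=C[C@@H](C#C)O
A1 | alternative 1 | tert-butyldimethylsilyl ether of (3S,9E)-heptadeca-1,9-dien-4,6-diyn-3-ol | C=C[C@@H](C#CC#CC/C=C/CCCCCCC)O[Si](C)(C)C(C)(C)C
A2 | alternative 1 | tert-butyldimethylsilyl ether of (3S,9R,10R)-9,10-epoxyheptadec-1-ene-4,6-diyn-3-ol | C=C[C@@H](C#CC#CC[C@H]1O[C@@H]1CCCCCCC)O[Si](C)(C)C(C)(C)C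
A3 | alternative 2 | (2S)-2-chlorononanal | CCCCCCC[C@H](Cl)C=O
A4 | alternative 2 | allenylboronic acid pinacol ester | C=C=CB1OC(C)(C)C(C)(C)O1
A5 | alternative 2 | (4R,5S)-5-chlorododec-1-yn-4-ol | C#CC[C@@H](O)[C@@H](Cl)CCCCCCC
A6 | alternative 3 | (2R,3R)-2-heptyl-3-(penta-2,4-diyn-1-yl)oxirane | C#CC#CC[C@H]1O[C@@H]1CCCCCCC
A7 | alternative 3 | acrolein | C=CC=O
A8 | alternative 3 | (3S,9R,10R)-9,10-epoxyheptadec-1-ene-4,6-diyn-3-ol | C=C[C@@H](C#CC#CC[C@H]1O[C@@H]1CCCCCCC)O
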